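## Retrosynthetic overview

1. 5 ⇒ 4: remove three Br (two on ring B, one on ring A). Each sits ortho to a free OH, so they go on last by electrophilic bromination.
2. 4 ⇒ 3: ring B of 4 is the reduced form of aryloxyquinone 3, made by a dithionite reduction in the same flask.
3. 3 ⇒ 1 + 2: cut the diaryl ether C–O bond, the only skeletal bond to be made. Ring B's carbon is a donor (enol-type) carbon in the hydroquinone; at the quinone level it is an acceptor (enolonium-type, polarity reversed) that takes the phenoxide oxygen of 1 and gives up bromide.
4. 1 and 2 are the reduced and oxidised forms of one commercial compound, so electron exchange between them changes nothing and no protecting group is needed. No ring is formed: ring A (the phenoxy ring) comes intact from 1 and ring B (the hydroquinone ring) from 2.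

Assumption: 5 has no stereocentre and no configurationally stable axis, so the SMILES defines one achiral compound and no stereocontrol is required.

## Route

Step 1
Reactants: 1 2,5-dibromobenzene-1,4-diol; 2 2,5-dibromocyclohexa-2,5-diene-1,4-dione
Product: 4 2-bromo-5-(2,5-dibromo-4-hydroxyphenoxy)benzene-1,4-diol, via aryloxyquinone 3 (not isolated)
Conditions: K2CO3 (1.0 equiv, limiting reagent), each partner in twofold excess, degassed MeCN, Ar, 0 °C, 4 h; then Na2S2O4 (3 equiv), H2O/EtOAc, 20 °C
Reagents that add atoms: none
Why: Proposed new method: the mono-phenoxide of 1 attacks a bromine-bearing carbon of 2 and bromide leaves (addition–elimination at a vinylogous acyl bromide), giving aryloxyquinone 3, which Na2S2O4 reduces to 4; electron exchange between 1 and 2 is degenerate, both partners are twofold symmetric so only one constitution can form, K2CO3 as the limiting reagent with both partners in excess holds the reaction at one substitution on each, and no stereocentre is formed; the closest known reaction is the K2CO3-mediated O-arylation of phenols by bromoquinones such as 2-bromo-1,4-naphthoquinone and tetrabromo-1,4-benzoquinone, and what is new is that a free hydroquinone serves as the phenol.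

Step 2
Reactants: 4 2-bromo-5-(2,5-dibromo-4-hydroxyphenoxy)benzene-1,4-diol
Product: 5 2,3,5-tribromo-6-(2,3,5-tribromo-4-hydroxyphenoxy)benzene-1,4-diol
Conditions: Br2 (3.1 equiv), AcOH, 20 → 45 °C, dark, 3 h
Reagents that add atoms: bromine, BrBr
Why: Electrophilic aromatic bromination (the standard Br2/AcOH bromination of hydroquinones and phenols): both C–H positions of ring B are ortho to a free OH, ring A has one C–H ortho to its free OH, and the last ring-A C–H is meta to OH on a ring that then carries three bromines, so three equivalents stop at 5; no stereocentre is formed.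

## Compound list

1 | 2,5-dibromobenzene-1,4-diol (2,5-dibromohydroquinone) | Oc1cc(Br)c(O)cc1Br | starting material
2 | 2,5-dibromocyclohexa-2,5-diene-1,4-dione (2,5-dibromo-1,4-benzoquinone) | O=C1C=C(Br)C(=O)C=C1Br | starting material
3 | 2-bromo-5-(2,5-dibromo-4-hydroxyphenoxy)cyclohexa-2,5-diene-1,4-dione (aryloxyquinone, not isolated) | O=C1C=C(Br)C(=O)C=C1Oc1cc(Br)c(O)cc1Br | intermediate
4 | 2-bromo-5-(2,5-dibromo-4-hydroxyphenoxy)benzene-1,4-diol | Oc1cc(Br)c(O)cc1Oc1cc(Br)c(O)cc1Br | intermediate
5 | 2,3,5-tribromo-6-(2,3,5-tribromo-4-hydroxyphenoxy)benzene-1,4-diol | Oc1c(Br)cc(Oc2c(O)c(Br)c(Br)c(O)c2Br)c(Br)c1Br | target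

## Step count and risks

Total step count: 2. Longest linear sequence: 2 steps (1 + 2 → 4 → 5).

The route has only two steps, so both are ranked. Step 1 is entered twice because it has two independent failure modes.

Risk 1, step 1 (over-reaction). The remaining C–Br of 3 can take a second phenoxide, and the second OH of the ring that came from 1 can attack a second molecule of 2, so oligomers can form. K2CO3 as the limiting reagent and the excess of both partners are meant to suppress this; after the dithionite treatment all unreacted material is recovered as 1. The fallback sets out from 1 and comes back to the route at 4. Compound 1 is mono-O-methylated (MeI 1.0 equiv, K2CO3, acetone; statistical, unreacted 1 recycled) to 2,5-dibromo-4-methoxyphenol F1. F1 has only one nucleophilic oxygen and cannot be oxidised to a quinone, so it can be used against a threefold excess of 2 (K2CO3, MeCN, 0 °C). This gives 2-bromo-5-(2,5-dibromo-4-methoxyphenoxy)cyclohexa-2,5-diene-1,4-dione F2. Na2S2O4 (EtOAc/H2O) reduces it to 2-bromo-5-(2,5-dibromo-4-methoxyphenoxy)benzene-1,4-diol F3. BBr3 (CH2Cl2, −78 → 20 °C) then removes the methyl group and gives 4.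

Risk 2, step 1 (wrong atom, or no bond at all). The phenoxide of 1 may react through its ortho carbon (C–C coupling), or 1 and 2 may settle as semiquinone radicals under base and not couple. An adduct formed by O-attack at a C–H carbon of 2 is no loss: it holds the same ether bond, is carried through step 2 with 4 and gives 5 with one equivalent of Br2 less. The fallback sets out from 1 and comes back to the route at 5, and replaces the quinone chemistry by a copper-mediated O-arylation. 2,5-Dibromo-4-methoxyphenol F1 (made from 1 as above) is coupled with commercial 2,5-dimethoxyphenylboronic acid (COc1ccc(OC)c(B(O)O)c1) under Chan–Lam conditions (Cu(OAc)2, pyridine, 4 Å sieves, CH2Cl2, air, 20 °C; aryl bromides are untouched). This gives 1,4-dibromo-2-(2,5-dimethoxyphenoxy)-5-methoxybenzene F4. BBr3 removes the three methyl groups to give 2-(2,5-dibromo-4-hydroxyphenoxy)benzene-1,4-diol F5. Br2 (4.2 equiv, AcOH, then Na2S2O4 wash) fills the three free positions of ring B and the one position ortho to the ring-A OH and gives 5.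

Risk 3, step 2. Br2 may oxidise ring B of 4 to the quinone while bromines are still missing, and HBr could then attack the aryloxy-bearing carbon and cleave the ether; a fourth bromine could also enter ring A. A wash with aqueous Na2S2O4 returns quinone-level material to the hydroquinone level, but it cannot repair a cleaved ether. The fallback sets out from 3 and comes back to the route at 5, and keeps ring B at the quinone level until all bromines are in place. Compound 3 is isolated after the coupling (dilute acid work-up, no dithionite, chromatography). Br2 (3.2 equiv) with NaOAc (3.2 equiv) in AcOH (20 → 60 °C) brominates ring A ortho to its OH and adds across each C–H double bond of the quinone ring; NaOAc takes up the HBr lost from each dibromide. This gives 2,3,5-tribromo-6-(2,3,5-tribromo-4-hydroxyphenoxy)cyclohexa-2,5-diene-1,4-dione F6. Na2S2O4 (EtOAc/H2O) then reduces F6 to 5.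

## Further compounds

F1 | step 1 | 2,5-dibromo-4-methoxyphenol | COc1cc(Br)c(O)cc1Br
F2 | step 1 | 2-bromo-5-(2,5-dibromo-4-methoxyphenoxy)cyclohexa-2,5-diene-1,4-dione | O=C1C=C(Br)C(=O)C=C1Oc1cc(Br)c(OC)cc1Br
F3 | step 1 | 2-bromo-5-(2,5-dibromo-4-methoxyphenoxy)benzene-1,4-diol | Oc1cc(Br)c(O)cc1Oc1cc(Br)c(OC)cc1Br
F4 | step 1 | 1,4-dibromo-2-(2,5-dimethoxyphenoxy)-5-methoxybenzene | COc1ccc(OC)c(Oc2cc(Br)c(OC)cc2Br)c1
F5 | step 1 | 2-(2,5-dibromo-4-hydroxyphenoxy)benzene-1,4-diol | Oc1ccc(O)c(Oc2cc(Br)c(O)cc2Br)c1
F6 | step 2 | 2,3,5-tribromo-6-(2,3,5-tribromo-4-hydroxyphenoxy)cyclohexa-2,5-diene-1,4-dione | O=C1C(Br)=C(Br)C(=O)C(Br)=C1Oc1cc(Br)c(O)c(Br)c1Br
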